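**Plan**

- **Retrosynthesis.** The six phenols are masked as TBS ethers. The C4–C(vinyl) bond between the bicyclo[3.2.1]oct-3-ene-2,8-dione and the (E)-styryl arm is cut together with a helper C3–O bond. The C5–C6 and C1–C7 bonds are then cut in a [5+2] sense, which leads to 2-bromo-6-methoxy-1,4-benzoquinone and silylated piceatannol.
- **Forward order.** The quinone supplies the six-membered ring C1–C2–C3–C4–C5–C8. The cycloaddition closes the five-membered ring C1–C8–C5–C6–C7. The arm is joined last, as a plain styrene.
- **Stereochemistry.** The E-stilbene gives the trans C6/C7 pair. The endo transition state puts the catechol ring under C2/C3 and fixes C1 and C5. A TADDOL–titanium complex sets the absolute sense. The E-alkene of the arm comes from syn insertion and syn β-hydride elimination.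
- **Enabling feature.** C4 is the β-carbon of the C2=O/C3=C4 enone, so C4–Br is a vinylogous acyl bromide that zerovalent palladium enters before C3–OTf. C1 and C5 are bridgeheads that cannot enolise (Bredt's rule), so the C2/C8 1,3-diketone and all four centres survive. The C3 oxygen, which the [5+2] step needs as donor on the central carbon of the C5–C4–C3–C2–C1 pentadienyl cation, is deleted by the same palladium charge.

Key step: step 7

The TADDOL–titanium complex is used as the enantiomer that, by shielding one quinone face, leads to the (1S,5R,6S,7S) adduct. Both enantiomers of the ligand are equally available.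

Abbreviation: TBSO = tert-butyldimethylsilyloxy.

Step 1
Reactants: 1 piceatannol, (E)-3,3',4,5'-tetrahydroxystilbene
Product: 2 (E)-3,3',4,5'-tetrakis(TBSO)stilbene
Conditions: TBSCl, imidazole, DMF, rt
Reagents that add atoms: tert-butyldimethylsilyl chloride, CC(C)(C)[Si](C)(C)Cl
Why: Standard imidazole-promoted silyl ether formation caps all four phenols, so that no free para-hydroxyl can form a quinone methide later and the final release needs only fluoride; no stereocentre is involved and the E-alkene is untouched.

Step 2
Reactants: 3 2-bromo-6-methoxyphenol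
Product: 4 2-bromo-6-methoxy-1,4-benzoquinone
Conditions: (KSO3)2NO, KH2PO4 buffer, H2O/acetone, 0 °C to rt
Reagents that add atoms: potassium nitrosodisulfonate, [K+].[K+].[O]N(S(=O)(=O)[O-])S(=O)(=O)[O-]
Why: Teuber oxidation, in which one nitrosodisulfonate radical removes the phenolic hydrogen and a second one delivers oxygen to the free para position of the 2,6-disubstituted phenol to give the para-quinone.

Step 3
Reactants: 2 (E)-3,3',4,5'-tetrakis(TBSO)stilbene; 4 2-bromo-6-methoxy-1,4-benzoquinone
Product: 5 (1S,5R,6S,7S)-4-bromo-3-hydroxy-7-[3,4-bis(TBSO)phenyl]-6-[3,5-bis(TBSO)phenyl]bicyclo[3.2.1]oct-3-ene-2,8-dione (7-aryl endo, 6-aryl exo)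
Conditions: TiCl4, Ti(OiPr)4, TADDOL of the handedness that delivers (1S,5R,6S,7S)-5, 4 Å MS, CH2Cl2, −78 °C; aq. NaHCO3
Reagents that add atoms: none
Why: Lewis-acid-promoted quinone–styrene [5+2] cycloaddition, in which titanium chelated by O1 and the methoxy oxygen makes quinone C3 (next to C–Br) the acceptor for the stilbene carbon that bears the resorcinol ring, the para-silyloxy-stabilised benzylic cation is closed by the enol ether carbon C5 across the C4 carbonyl with loss of the methyl group, the bromine at the neighbouring carbon disfavours the [2+2] closure, the E-alkene gives the trans C6/C7 pair, the endo transition state places the catechol ring under C2/C3, and the TADDOLate blocks one quinone face so that all four centres are set in one absolute sense.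

Step 4
Reactants: 5 bromo enol adduct
Product: 6 (1S,5R,6S,7S)-4-bromo-7-[3,4-bis(TBSO)phenyl]-6-[3,5-bis(TBSO)phenyl]-2,8-dioxobicyclo[3.2.1]oct-3-en-3-yl trifluoromethanesulfonate
Conditions: Tf2O, 2,6-lutidine, CH2Cl2, −78 °C
Reagents that add atoms: trifluoromethanesulfonic anhydride, O=S(=O)(OS(=O)(=O)C(F)(F)F)C(F)(F)F
Why: O-sulfonylation of the acidic C3 enol of a diosphenol with a hindered pyridine base; C1 and C5 are bridgeheads, so no other enolate can form and the four stereocentres are not touched.

Step 5
Reactants: 7 3,4-dihydroxybenzaldehyde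
Product: 8 3,4-bis(TBSO)benzaldehyde
Conditions: TBSCl, imidazole, DMF, rt
Reagents that add atoms: tert-butyldimethylsilyl chloride, CC(C)(C)[Si](C)(C)Cl
Why: Standard silyl ether formation on a catechol; the aldehyde is inert to these conditions.

Step 6
Reactants: 8 3,4-bis(TBSO)benzaldehyde
Product: 9 3,4-bis(TBSO)styrene
Conditions: MePPh3Br, n-BuLi, THF, 0 °C, then 8, 0 °C to rt
Reagents that add atoms: methyltriphenylphosphonium bromide, C[P+](c1ccccc1)(c1ccccc1)c1ccccc1.[Br-]
Why: Wittig methylenation of an aromatic aldehyde with the non-stabilised ylide, which aryl silyl ethers tolerate at low temperature.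

Step 7
Reactants: 6 bromo enol triflate; 9 3,4-bis(TBSO)styrene
Product: 11 (1R,5S,6S,7S)-4-{(E)-2-[3,4-bis(TBSO)phenyl]ethenyl}-7-[3,4-bis(TBSO)phenyl]-6-[3,5-bis(TBSO)phenyl]bicyclo[3.2.1]oct-3-ene-2,8-dione, via styryl enol triflate 10 (not isolated)
Conditions: Pd2(dba)3, P(t-Bu)3, Cy2NMe, dioxane, rt; then dppf, HCO2H, Cy2NMe, 60 °C
Reagents that add atoms: none
Why: Zerovalent palladium carrying one P(t-Bu)3 inserts into the C4–Br bond of 6 (a vinylogous acyl bromide, with a ligand known to prefer halide over triflate), styrene 9 inserts syn with the new C–C bond at its unsubstituted carbon, and syn β-hydride elimination releases the E-dienone 10 while Cy2NMe takes up HBr. After dppf and formic acid are added, the chelated zerovalent palladium enters the remaining C3–OTf bond, formate replaces triflate and loses CO2, and the vinylpalladium hydride collapses to C3–H to give 11. The closest known reaction types are the Mizoroki–Heck reaction of β-halo enones with styrenes and the formate hydrogenolysis of enol triflates, run here one after the other in one flask. No ring is closed and no stereocentre is made; the only new stereo-element, the E-alkene, is controlled by the syn/syn course of the Heck cycle, with the aryl group trans to the ring. The step needs site selectivity (C4–Br before C3–OTf), secured by the β-carbonyl activation of C4 and the order of ligands, and regioselectivity for the terminal styrene carbon, secured by the neutral halide pathway and the bulk around C4. The base-labile non-enolisable C2/C8 1,3-diketone and the centres C1, C5, C6 and C7 survive because only a hindered tertiary amine is present, C1 and C5 are bridgeheads, and the para-oxygen of the C7 aryl group is still silylated, so that no retro-Michael opening of C1–C7 can start.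

Step 8
Reactants: 11 hexa-TBS ether
Product: 12 (1R,5S,6S,7S)-7-(3,4-dihydroxyphenyl)-6-(3,5-dihydroxyphenyl)-4-[(E)-2-(3,4-dihydroxyphenyl)ethenyl]bicyclo[3.2.1]oct-3-ene-2,8-dione (target)
Conditions: Et3N·3HF, THF, 0 °C to rt, under argon
Reagents that add atoms: none
Why: Fluoride-driven cleavage of aryl silyl ethers in a slightly acidic medium keeps every phenol protonated, so that the phenoxide-triggered retro-Michael cleavage of C1–C7 and the retro-Claisen cleavage of the 1,3-diketone are avoided and no stereocentre is disturbed.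

**Compound list**

1 | piceatannol | Oc1cc(O)cc(/C=C/c2ccc(O)c(O)c2)c1 | starting material
2 | (E)-3,3',4,5'-tetrakis(TBSO)stilbene | CC(C)(C)[Si](C)(C)Oc1cc(O[Si](C)(C)C(C)(C)C)cc(/C=C/c2ccc(O[Si](C)(C)C(C)(C)C)c(O[Si](C)(C)C(C)(C)C)c2)c1 | intermediate
3 | 2-bromo-6-methoxyphenol | COc1cccc(Br)c1O | starting material
4 | 2-bromo-6-methoxy-1,4-benzoquinone | COC1=CC(=O)C=C(Br)C1=O | intermediate
5 | (1S,5R,6S,7S)-4-bromo-3-hydroxy [5+2] adduct | O=C1C(O)=C(Br)[C@H]2C(=O)[C@@H]1[C@@H](c1ccc(O[Si](C)(C)C(C)(C)C)c(O[Si](C)(C)C(C)(C)C)c1)[C@@H]2c1cc(O[Si](C)(C)C(C)(C)C)cc(O[Si](C)(C)C(C)(C)C)c1 | intermediate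
6 | (1S,5R,6S,7S)-4-bromo C3 enol triflate | O=C1C(OS(=O)(=O)C(F)(F)F)=C(Br)[C@H]2C(=O)[C@@H]1[C@@H](c1ccc(O[Si](C)(C)C(C)(C)C)c(O[Si](C)(C)C(C)(C)C)c1)[C@@H]2c1cc(O[Si](C)(C)C(C)(C)C)cc(O[Si](C)(C)C(C)(C)C)c1 | intermediate
7 | 3,4-dihydroxybenzaldehyde | O=Cc1ccc(O)c(O)c1 | starting material
8 | 3,4-bis(TBSO)benzaldehyde | O=Cc1ccc(O[Si](C)(C)C(C)(C)C)c(O[Si](C)(C)C(C)(C)C)c1 | intermediate
9 | 3,4-bis(TBSO)styrene | C=Cc1ccc(O[Si](C)(C)C(C)(C)C)c(O[Si](C)(C)C(C)(C)C)c1 | intermediate
10 | (1S,5S,6S,7S)-4-[(E)-styryl] C3 enol triflate | O=C1C(OS(=O)(=O)C(F)(F)F)=C(/C=C/c2ccc(O[Si](C)(C)C(C)(C)C)c(O[Si](C)(C)C(C)(C)C)c2)[C@H]2C(=O)[C@@H]1[C@@H](c1ccc(O[Si](C)(C)C(C)(C)C)c(O[Si](C)(C)C(C)(C)C)c1)[C@@H]2c1cc(O[Si](C)(C)C(C)(C)C)cc(O[Si](C)(C)C(C)(C)C)c1 | intermediate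
11 | (1R,5S,6S,7S)-hexa-TBS ether of the target | O=C1C=C(/C=C/c2ccc(O[Si](C)(C)C(C)(C)C)c(O[Si](C)(C)C(C)(C)C)c2)[C@H]2C(=O)[C@@H]1[C@@H](c1ccc(O[Si](C)(C)C(C)(C)C)c(O[Si](C)(C)C(C)(C)C)c1)[C@@H]2c1cc(O[Si](C)(C)C(C)(C)C)cc(O[Si](C)(C)C(C)(C)C)c1 | intermediate
12 | target, (1R,5S,6S,7S) | O=C1C=C(/C=C/c2ccc(O)c(O)c2)[C@H]2C(=O)[C@@H]1[C@@H](c1ccc(O)c(O)c1)[C@@H]2c1cc(O)cc(O)c1 | target

**Step count**

Total step count: 8. Longest linear sequence: 5 steps (3 → 4 → 5 → 6 → 11 → 12; the branch from 1 is equally long).

**Steps most likely to fail**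

Step 3. The zwitterion may collapse in the [2+2] or [3+2] mode instead of the [5+2] mode. The para silyl group may be lost from the cationic intermediate. The chiral titanium complex may discriminate poorly between the quinone faces. The fallback gives up reagent control and relies on resolution. It sets out from 2 and 4, which are combined with excess achiral TiCl4 in CH2Cl2 at −78 °C, the promoter regime best known to favour the bicyclo[3.2.1] closure. This should give 5 together with its mirror image, the (1R,5S,6R,7R)-bromo enol F1. The two are separated by preparative chromatography on a chiral stationary phase, and the route is rejoined at 5.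

Step 7. Site selectivity between C4–Br and C3–OTf may be lost. A second Heck event may occur at C3. The dienone may undergo conjugate reduction in the formate stage. The fallback removes the competing electrophile by changing the order of events. It sets out from 5 and 9, which are coupled by a Mizoroki–Heck reaction on the free enol (Pd2(dba)3, P(t-Bu)3, Cy2NMe) to the (1S,5S,6S,7S)-3-hydroxy-4-styryl enedione F2. This is triflated (Tf2O, 2,6-lutidine), and the route is rejoined at 10, now isolated. Compound 10 is reduced in a separate flask with Pd(OAc)2, dppf, HCO2H and Et3N to 11.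

Step 8. A phenoxide may open C1–C7 by a retro-Michael process, followed by aromatisation to a dihydrobenzofuran isomer. The free catechols may also be oxidised by air during isolation. The fallback swaps the protecting group so that a robust compound can be purified and then released under neutral conditions. It sets out from 11, which is treated with Et3N·3HF and then, in the same flask, with Ac2O and pyridine to give the (1R,5S,6S,7S)-hexaacetate F3. After purification, F3 is deacetylated with NH4OAc in aqueous MeOH at rt, and the route is rejoined at 12.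

**Further compounds**

F1 | step 3 | (1R,5S,6R,7R)-4-bromo-3-hydroxy adduct, enantiomer of 5 | O=C1C(O)=C(Br)[C@@H]2C(=O)[C@H]1[C@H](c1ccc(O[Si](C)(C)C(C)(C)C)c(O[Si](C)(C)C(C)(C)C)c1)[C@H]2c1cc(O[Si](C)(C)C(C)(C)C)cc(O[Si](C)(C)C(C)(C)C)c1
F2 | step 7 | (1S,5S,6S,7S)-3-hydroxy-4-{(E)-2-[3,4-bis(TBSO)phenyl]ethenyl} enedione | O=C1C(O)=C(/C=C/c2ccc(O[Si](C)(C)C(C)(C)C)c(O[Si](C)(C)C(C)(C)C)c2)[C@H]2C(=O)[C@@H]1[C@@H](c1ccc(O[Si](C)(C)C(C)(C)C)c(O[Si](C)(C)C(C)(C)C)c1)[C@@H]2c1cc(O[Si](C)(C)C(C)(C)C)cc(O[Si](C)(C)C(C)(C)C)c1
F3 | step 8 | (1R,5S,6S,7S)-hexaacetate of the target | O=C1C=C(/C=C/c2ccc(OC(C)=O)c(OC(C)=O)c2)[C@H]2C(=O)[C@@H]1[C@@H](c1ccc(OC(C)=O)c(OC(C)=O)c1)[C@@H]2c1cc(OC(C)=O)cc(OC(C)=O)c1
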